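**Retrosynthetic overview**
1. Target 20 ⇐ Luche reduction of C7 enone 19 ⇐ allylic oxidation, anisoylation and OH-directed ketone reduction of the trans-fused hydroazulenone 15.
2. 15 ⇐ key 1,2-shift: semipinacol rearrangement of the all-cis decalin triol monomesylate 14 (C4a moves from C8a to C1: one ring 6→5, the other 6→7, trans fusion set by inversion).
3. Triol 13 ⇐ OH-directed syn-dihydroxylation of dienol 11 ⇐ i-PrMgCl + dienone 10.
4. 10 ⇐ Wichterle annulation of 8 ⇐ new Pd-catalysed asymmetric alkylation of the dienolate of 5 with 1,3-dichlorobut-2-ene (the only step that sets absolute configuration) ⇐ 3-methylcyclohexenone + MeI.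
5. Ring order: cyclohexenone (bought) → second six-membered ring (annulation) → both rings reshaped to 5/7 in the shift; the anisoyl unit comes from anisole + oxalyl chloride.

Assumption: MeI, i-PrMgCl, oxalyl chloride, OsO4, t-BuOOH and water are treated as atom-donating reagents (not numbered); 1,3-dichlorobut-2-ene is the commercial E/Z mixture and LDA a commercial solution.

**Step 1**
Reactants: 1 anisole
Product: 2 4-methoxybenzoyl chloride
Conditions: (COCl)2 (2.5 equiv), AlCl3 (1.1 equiv), CH2Cl2, −10 → 0 °C; ice quench, vacuum distillation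
Reagents that add atoms: oxalyl chloride ClC(=O)C(=O)Cl
Why: Friedel–Crafts chlorocarbonylation: the ClCO+ equivalent attacks para to OMe, and excess oxalyl chloride at low temperature keeps the acid chloride from acylating a second anisole.

**Step 2**
Reactants: 3 3-methylcyclohex-2-en-1-one
Product: 5 (±)-3,6-dimethylcyclohex-2-en-1-one, via lithium dienolate 4 (not isolated)
Conditions: LDA (1.05 equiv), THF, −78 °C; MeI, −78 → 0 °C
Reagents that add atoms: iodomethane CI
Why: Kinetic α′-deprotonation gives the cross-conjugated dienolate, which is C-methylated (enolate alkylation); the new stereocentre is racemic and is erased again in step 3.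

**Step 3**
Reactants: 5 (±)-3,6-dimethylcyclohex-2-en-1-one, 6 1,3-dichlorobut-2-ene
Product: 8 (S)-6-(3-chlorobut-2-en-1-yl)-3,6-dimethylcyclohex-2-en-1-one, via lithium dienolate 7 (not isolated)
Conditions: LDA (1.05 equiv), THF, −78 °C; then Pd2(dba)3 (2.5 mol %), (S)-t-Bu-PHOX (6 mol %), 6 (1.2 equiv), −40 → 0 °C
Reagents that add atoms: none
Why: Proposed new method: Pd(0)/PHOX ionises only the allylic C–Cl bond of 6 to a (1-chloro-1-methylallyl)Pd cation (the vinylic C–Cl bond is inert under these conditions), the planar tetrasubstituted dienolate 7 binds Pd through oxygen, and reductive elimination at the unsubstituted allyl terminus from the ligand-selected enolate face gives the (S) quaternary centre stereoconvergently from racemic 5 (ligand sense taken by analogy with 2-allyl-2-methylcyclohexanone); the closest known reactions are Pd-catalysed asymmetric allylic alkylations of non-stabilised ketone enolates to α-quaternary cyclohexanones (2-chloroallyl electrophiles included) and the racemic Wichterle alkylation.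

**Step 4**
Reactants: 8 (S)-6-(3-chlorobut-2-en-1-yl)-3,6-dimethylcyclohex-2-en-1-one
Product: 10 (S)-4a,7-dimethyl-4,4a,5,6-tetrahydronaphthalen-2(3H)-one, via diketone 9 (not isolated)
Conditions: 90% H2SO4, 0 → 25 °C; ice
Reagents that add atoms: water O
Why: Wichterle annulation: acid hydrolysis of the vinyl chloride gives methyl ketone 9, whose enol condenses with the protonated ring carbonyl (intramolecular aldol condensation) to the linearly conjugated dienone; the quaternary centre cannot epimerise.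

**Step 5**
Reactants: 10 (S)-4a,7-dimethyl-4,4a,5,6-tetrahydronaphthalen-2(3H)-one
Product: 11 (2R,4aS)-4a,7-dimethyl-2-(propan-2-yl)-2,3,4,4a,5,6-hexahydronaphthalen-2-ol
Conditions: i-PrMgCl (1.5 equiv), LaCl3·2LiCl (1.0 equiv), THF, −40 → 0 °C; aq. NH4Cl
Reagents that add atoms: isopropylmagnesium chloride CC(C)[Mg]Cl
Why: Lanthanide-promoted Grignard 1,2-addition; axial attack on the half-chair enone anti to the angular methyl (the sense expected by analogy with hydride and alkyl additions to 4a-methyl octalenones and 4-en-3-one steroids) places OH cis to CH3 (2R), and the minor epimer is removed by chromatography.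

**Step 6**
Reactants: 11 (2R,4aS)-4a,7-dimethyl-2-(propan-2-yl)-2,3,4,4a,5,6-hexahydronaphthalen-2-ol
Product: 13 (1S,2R,4aS,8aR)-4a,7-dimethyl-2-(propan-2-yl)-1,2,3,4,4a,5,6,8a-octahydronaphthalene-1,2,8a-triol, via osmate ester 12 (not isolated)
Conditions: OsO4 (1.05 equiv), TMEDA (1.1 equiv), CH2Cl2, −78 °C; then aq. Na2SO3, THF, 60 °C
Reagents that add atoms: osmium tetroxide O=[Os](=O)(=O)=O
Why: Hydrogen-bond-directed syn-dihydroxylation: the OsO4·TMEDA complex is held by the tertiary allylic OH and adds to the adjacent C1=C8a bond on the OH face, giving the all-cis triol (1-OH, 2-OH, 8a-OH and 4a-CH3 on one face); one equivalent spares the remote C7=C8 bond.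

**Step 7**
Reactants: 13 (1S,2R,4aS,8aR)-4a,7-dimethyl-2-(propan-2-yl)-1,2,3,4,4a,5,6,8a-octahydronaphthalene-1,2,8a-triol
Product: 15 (3R,3aR,8aS)-3-hydroxy-6,8a-dimethyl-3-(propan-2-yl)-2,3,3a,7,8,8a-hexahydroazulen-4(1H)-one, via mesylate 14 (not isolated)
Conditions: MsCl (1.2 equiv), Et3N, CH2Cl2, −20 °C; then KOt-Bu (2.5 equiv), THF, −20 → 0 °C, cold AcOH quench
Reagents that add atoms: none
Why: Semipinacol (pinacol-type) 1,2-shift: in the chair with equatorial i-Pr and equatorial OMs the C8a–C4a bond is antiperiplanar to C1–OMs, so the C8a alkoxide pushes the quaternary C4a from C8a to C1 with inversion at C1, which contracts one ring to the cyclopentane, expands the other to the cycloheptenone and fixes the trans ring fusion; the all-cis geometry excludes epoxide formation and E2, and the tertiary migrating carbon should outrun the primary C3 that the C2 alkoxide could push.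

**Step 8**
Reactants: 15 (3R,3aR,8aS)-3-hydroxy-6,8a-dimethyl-3-(propan-2-yl)-2,3,3a,7,8,8a-hexahydroazulen-4(1H)-one
Product: 16 (3R,3aS,4S,8aS)-6,8a-dimethyl-3-(propan-2-yl)-1,2,3,3a,4,7,8,8a-octahydroazulene-3,4-diol
Conditions: Me4NBH(OAc)3 (5 equiv), MeCN/AcOH (1:1), −30 → 0 °C
Reagents that add atoms: none
Why: Hydroxyl-directed (Evans–Saksena type) 1,2-reduction: the tertiary 3-OH exchanges onto boron and delivers hydride intramolecularly to the face of C4 on which it sits, giving the 1,3-anti diol (4S) without touching the alkene.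

**Step 9**
Reactants: 16 (3R,3aS,4S,8aS)-6,8a-dimethyl-3-(propan-2-yl)-1,2,3,3a,4,7,8,8a-octahydroazulene-3,4-diol, 2 4-methoxybenzoyl chloride
Product: 17 (3R,3aS,4S,8aS)-3-hydroxy-6,8a-dimethyl-3-(propan-2-yl)-1,2,3,3a,4,7,8,8a-octahydroazulen-4-yl 4-methoxybenzoate
Conditions: pyridine, DMAP (0.2 equiv), CH2Cl2, 0 → 25 °C
Reagents that add atoms: none
Why: DMAP-catalysed acylation; only the secondary allylic OH reacts, the hindered tertiary OH is inert.

**Step 10**
Reactants: 17 (3R,3aS,4S,8aS)-3-hydroxy-6,8a-dimethyl-3-(propan-2-yl)-1,2,3,3a,4,7,8,8a-octahydroazulen-4-yl 4-methoxybenzoate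
Product: 19 (3R,3aS,4S,8aR)-3-hydroxy-6,8a-dimethyl-7-oxo-3-(propan-2-yl)-1,2,3,3a,4,7,8,8a-octahydroazulen-4-yl 4-methoxybenzoate, via allylic alcohol 18 (not isolated)
Conditions: SeO2 (cat.), t-BuOOH, CH2Cl2, 25 °C; aq. Na2S2O3 wash; then Dess–Martin periodinane, NaHCO3, CH2Cl2, 0 °C
Reagents that add atoms: tert-butyl hydroperoxide CC(C)(C)OO
Why: SeO2 allylic oxidation (ene reaction then [2,3]-shift) hydroxylates the ring CH2 next to the more substituted alkene carbon (C7) without allylic transposition, and both C7 epimers converge on the enone in the Dess–Martin oxidation.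

**Step 11**
Reactants: 19 (3R,3aS,4S,8aR)-3-hydroxy-6,8a-dimethyl-7-oxo-3-(propan-2-yl)-1,2,3,3a,4,7,8,8a-octahydroazulen-4-yl 4-methoxybenzoate
Product: 20 (3R,3aS,4S,7R,8aR)-3,7-dihydroxy-6,8a-dimethyl-3-(propan-2-yl)-1,2,3,3a,4,7,8,8a-octahydroazulen-4-yl 4-methoxybenzoate
Conditions: NaBH4, CeCl3·7H2O, MeOH, −78 °C
Reagents that add atoms: none
Why: Luche 1,2-reduction: hydride adds to C7 from the face anti to the pseudo-axial, 1,3-related 8a-methyl, so the new OH is cis to that methyl (7R); the ester and the tertiary alcohol are untouched.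

**Compound list**
1 | anisole | COc1ccccc1 | starting material
2 | 4-methoxybenzoyl chloride | COc1ccc(cc1)C(Cl)=O | intermediate
3 | 3-methylcyclohex-2-en-1-one | CC1=CC(=O)CCC1 | starting material
4 | lithium 5-methylcyclohexa-1,5-dien-1-olate | [Li]OC1=CCCC(C)=C1 | intermediate
5 | (±)-3,6-dimethylcyclohex-2-en-1-one | CC1CCC(C)=CC1=O | intermediate
6 | 1,3-dichlorobut-2-ene (E/Z mixture) | CC(Cl)=CCCl | starting material
7 | lithium 2,5-dimethylcyclohexa-1,5-dien-1-olate | [Li]OC1=C(C)CCC(C)=C1 | intermediate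
8 | (S)-6-(3-chlorobut-2-en-1-yl)-3,6-dimethylcyclohex-2-en-1-one (E/Z at the vinyl chloride) | CC(Cl)=CC[C@]1(C)CCC(C)=CC1=O | intermediate
9 | (S)-3,6-dimethyl-6-(3-oxobutyl)cyclohex-2-en-1-one | CC(=O)CC[C@]1(C)CCC(C)=CC1=O | intermediate
10 | (S)-4a,7-dimethyl-4,4a,5,6-tetrahydronaphthalen-2(3H)-one | O=C1CC[C@]2(C)CCC(C)=CC2=C1 | intermediate
11 | (2R,4aS)-4a,7-dimethyl-2-(propan-2-yl)-2,3,4,4a,5,6-hexahydronaphthalen-2-ol (OH cis to 4a-CH3) | CC(C)[C@]1(O)CC[C@]2(C)CCC(C)=CC2=C1 | intermediate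
12 | cyclic osmate(VI) ester of 13 across O-1 and O-8a, TMEDA adduct | O=[Os]1(=O)O[C@]23C=C(C)CC[C@@]2(C)CC[C@@](O)(C(C)C)[C@@H]3O1.CN(C)CCN(C)C | intermediate
13 | (1S,2R,4aS,8aR)-4a,7-dimethyl-2-(propan-2-yl)-1,2,3,4,4a,5,6,8a-octahydronaphthalene-1,2,8a-triol (three OH and 4a-CH3 all cis) | O[C@]12C=C(C)CC[C@@]1(C)CC[C@@](O)(C(C)C)[C@@H]2O | intermediate
14 | (1S,2R,4aS,8aR)-2,8a-dihydroxy-4a,7-dimethyl-2-(propan-2-yl)-1,2,3,4,4a,5,6,8a-octahydronaphthalen-1-yl methanesulfonate | O[C@]12C=C(C)CC[C@@]1(C)CC[C@@](O)(C(C)C)[C@@H]2OS(C)(=O)=O | intermediate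
15 | (3R,3aR,8aS)-3-hydroxy-6,8a-dimethyl-3-(propan-2-yl)-2,3,3a,7,8,8a-hexahydroazulen-4(1H)-one (trans-fused) | O=C2C=C(C)CC[C@@]3(C)CC[C@@](O)(C(C)C)[C@H]23 | intermediate
16 | (3R,3aS,4S,8aS)-6,8a-dimethyl-3-(propan-2-yl)-1,2,3,3a,4,7,8,8a-octahydroazulene-3,4-diol | O[C@H]2C=C(C)CC[C@@]3(C)CC[C@@](O)(C(C)C)[C@H]23 | intermediate
17 | (3R,3aS,4S,8aS)-3-hydroxy-6,8a-dimethyl-3-(propan-2-yl)-1,2,3,3a,4,7,8,8a-octahydroazulen-4-yl 4-methoxybenzoate | COc1ccc(C(=O)O[C@H]2C=C(C)CC[C@@]3(C)CC[C@@](O)(C(C)C)[C@H]23)cc1 | intermediate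
18 | (3R,3aS,4S,8aR)-3,7-dihydroxy-6,8a-dimethyl-3-(propan-2-yl)-1,2,3,3a,4,7,8,8a-octahydroazulen-4-yl 4-methoxybenzoate, mixture of C7 epimers | COc1ccc(C(=O)O[C@H]2C=C(C)C(O)C[C@@]3(C)CC[C@@](O)(C(C)C)[C@H]23)cc1 | intermediate
19 | (3R,3aS,4S,8aR)-3-hydroxy-6,8a-dimethyl-7-oxo-3-(propan-2-yl)-1,2,3,3a,4,7,8,8a-octahydroazulen-4-yl 4-methoxybenzoate | COc1ccc(C(=O)O[C@H]2C=C(C)C(=O)C[C@@]3(C)CC[C@@](O)(C(C)C)[C@H]23)cc1 | intermediate
20 | (3R,3aS,4S,7R,8aR)-3,7-dihydroxy-6,8a-dimethyl-3-(propan-2-yl)-1,2,3,3a,4,7,8,8a-octahydroazulen-4-yl 4-methoxybenzoate (CNP0251753.2) | COc1ccc(C(=O)O[C@H]2C=C(C)[C@H](O)C[C@@]3(C)CC[C@@](O)(C(C)C)[C@H]23)cc1 | target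

**Step count and risks**
Total steps: 11. Longest linear sequence: 10 (3 → 20, steps 2–11); step 1 is a one-step side branch.

The three steps most likely to fail:

Step 3 (the proposed new asymmetric alkylation; risks are low ee, uncatalysed background alkylation and branched allylation). The fallback uses known chemistry, sets out from 5 and returns at 10. Hydrogenation of 5 (H2, Pd/C, EtOAc) gives 2,5-dimethylcyclohexan-1-one F1. Condensation with (R)-1-phenylethylamine (toluene, Dean–Stark) gives the imine F2. Its more substituted secondary enamine tautomer adds to but-3-en-2-one under auxiliary control (chiral-imine Michael addition, THF, 25 °C) to give the adduct imine F3. Aqueous AcOH releases the (2S)-diketone F4. NaOMe/MeOH closes it to the octalone F5 (Robinson annulation). Chloranil in refluxing t-BuOH dehydrogenates the 4-en-3-one to the 4,6-dienone 10; the C7 stereocentre of F5 disappears in this step.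

Step 6 (the OsO4 must add on the face of the OH, syn to the angular methyl, and at the correct double bond of the diene). The fallback sets out from 11 and returns at 13. VO(acac)2/t-BuOOH epoxidises only the allylic-alcohol double bond, syn to OH, to give the epoxy alcohol F6. Pd2(dba)3/P(Oi-Pr)3 under CO2 (1 atm, THF) opens this vinyl epoxide to a π-allyl-Pd alkoxide, which is carboxylated and recloses with overall retention to the cis cyclic carbonate F7. K2CO3/MeOH then gives triol 13.

Step 7 (competing migration of C3 driven by the C2 alkoxide, and retro-aldol or epimerisation of 15 under base). The fallback blocks the competing oxygen; it sets out from osmate ester 12 in the flask of step 6 and returns at 15. TESOTf/2,6-lutidine silylates the only free hydroxyl of 12 to give the silylated osmate ester F8. Aqueous Na2SO3 releases the 2-O-triethylsilyl diol F9. MsCl/Et3N gives the mesylate F10. KOt-Bu (1.2 equiv, THF, −20 °C) can now only trigger the shift from the C8a alkoxide, giving the silyl ether F11. HF·pyridine (THF, 0 °C) gives 15.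

**Further compounds**
F1 | step 3 | 2,5-dimethylcyclohexan-1-one (cis/trans mixture) | CC1CCC(C)C(=O)C1
F2 | step 3 | (1R)-N-(2,5-dimethylcyclohexylidene)-1-phenylethan-1-amine | C[C@@H](N=C1CC(C)CCC1C)c1ccccc1
F3 | step 3 | (1R)-N-[(2S)-2,5-dimethyl-2-(3-oxobutyl)cyclohexylidene]-1-phenylethan-1-amine (C5 epimers) | CC(=O)CC[C@]1(C)CCC(C)CC1=N[C@H](C)c1ccccc1
F4 | step 3 | (2S)-2,5-dimethyl-2-(3-oxobutyl)cyclohexan-1-one (C5 epimers) | CC(=O)CC[C@]1(C)CCC(C)CC1=O
F5 | step 3 | (4aS)-4a,7-dimethyl-4,4a,5,6,7,8-hexahydronaphthalen-2(3H)-one (C7 epimers) | O=C1CC[C@]2(C)CCC(C)CC2=C1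
F6 | step 6 | (1S,2R,4aS,8aR)-1,8a-epoxy-4a,7-dimethyl-2-(propan-2-yl)-1,2,3,4,4a,5,6,8a-octahydronaphthalen-2-ol (epoxide cis to OH and to 4a-CH3) | O1[C@]23C=C(C)CC[C@@]2(C)CC[C@@](O)(C(C)C)[C@H]13
F7 | step 6 | cyclic 1,8a-carbonate of triol 13 (cis) | O=C1O[C@]23C=C(C)CC[C@@]2(C)CC[C@@](O)(C(C)C)[C@@H]3O1
F8 | step 7 | 2-O-triethylsilyl ether of osmate ester 12, TMEDA adduct | O=[Os]1(=O)O[C@]23C=C(C)CC[C@@]2(C)CC[C@@](O[Si](CC)(CC)CC)(C(C)C)[C@@H]3O1.CN(C)CCN(C)C
F9 | step 7 | (1R,2R,4aS,8aR)-4a,7-dimethyl-2-(propan-2-yl)-2-[(triethylsilyl)oxy]-1,2,3,4,4a,5,6,8a-octahydronaphthalene-1,8a-diol | O[C@]12C=C(C)CC[C@@]1(C)CC[C@@](O[Si](CC)(CC)CC)(C(C)C)[C@@H]2O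
F10 | step 7 | 1-methanesulfonate of F9 | O[C@]12C=C(C)CC[C@@]1(C)CC[C@@](O[Si](CC)(CC)CC)(C(C)C)[C@@H]2OS(C)(=O)=O
F11 | step 7 | (3R,3aR,8aS)-6,8a-dimethyl-3-(propan-2-yl)-3-[(triethylsilyl)oxy]-2,3,3a,7,8,8a-hexahydroazulen-4(1H)-one | O=C2C=C(C)CC[C@@]3(C)CC[C@@](O[Si](CC)(CC)CC)(C(C)C)[C@H]23
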